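The depsidone is cut at the ester C–O bond on ring B carbon 1. Ring A carbons 1 to 6 carry CH3, H, OH, CH2OH, ether O, ester carbonyl; ring B carbons 1 to 6 carry ester O, CH2OH, OH, lactone carbonyl, lactol carbon, ether O. The free hydroxyl on ring B carbon 3 is para to the ether oxygen on carbon 6, so oxidation gives a carbon 6 monoketal dienone whose only unsubstituted β carbon is carbon 1; the ring A carboxyl adds there and methanol loss rearomatises, closing the seven-membered lactone in one operation. The precursor is a diaryl ether acid with acetonide ring A and methoxyphthalide ring B bearing free phenol and silylated hydroxymethyl.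

Key step: step 13

Remark on the chemistry (assumption): the lactol carbon of a 3-hydroxyphthalide epimerises by ring–chain tautomerism in water near neutral pH and under base. It is therefore carried as a racemic methyl acetal, fixed as the (S) acylal in step 15 and released in step 16 under neutral, non-aqueous conditions. Afterwards solutions should be kept cold and free of base.

Design points:
- The carboxyl on ring A carbon 6 is carried as a benzyl ester and freed by hydrogenolysis, because an ester flanked by two ortho substituents would need hydrolytic conditions that open the phthalide.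
- The hydroxymethyl on ring B carbon 2 is a silyl ether, not an ester, because an acyloxymethyl group next to the phenol and α to the dienone would be a leaving group.
- Attack of the carboxyl at carbon 1 or at carbon 5 of ring B would each close a seven-membered ring; selectivity rests on carbon 5 being fully substituted.
- The diaryl ether is made while ring B carbon 1 still bears hydrogen, so the coupling has only three ortho substituents to overcome.

Step 1
Reactants: 1 orsellinic acid (2,4-dihydroxy-6-methylbenzoic acid)
Product: 2 benzyl 2,4-dihydroxy-6-methylbenzoate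
Conditions: BnBr, KHCO3, DMF, 25 °C
Reagents that add atoms: benzyl bromide, BrCc1ccccc1
Why: Carboxylate O-alkylation (SN2) under bicarbonate leaves the two less acidic phenols untouched.

Step 2
Reactants: 2 benzyl 2,4-dihydroxy-6-methylbenzoate
Product: 3 benzyl 3-formyl-2,4-dihydroxy-6-methylbenzoate
Conditions: Cl2CHOMe, TiCl4, CH2Cl2, −15 to 0 °C; aqueous HCl work-up
Reagents that add atoms: dichloromethyl methyl ether, COC(Cl)Cl; water, O
Why: Rieche formylation is steered by the titanium phenoxide and ester chelate to the ring carbon between the two hydroxyls (ring A carbon 4), and the minor isomer formylated next to the methyl group is to be removed by crystallisation.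

Step 3
Reactants: 3 benzyl 3-formyl-2,4-dihydroxy-6-methylbenzoate
Product: 5 benzyl 5-hydroxy-2,2,7-trimethyl-4H-1,3-benzodioxine-6-carboxylate, via triol 4 (not isolated)
Conditions: NaBH4, THF–MeOH, 0 °C; work-up at pH 6; then Me2C(OMe)2, PPTS, acetone, 25 °C
Reagents that add atoms: 2,2-dimethoxypropane, COC(C)(C)OC
Why: Borohydride reduction of the aldehyde followed by acid-catalysed transketalisation under equilibrating conditions should tie the new CH2OH to the hydroxyl para to the ester (on ring A carbon 3), since the hydroxyl ortho to the ester stays hydrogen-bonded to the ester carbonyl.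

Step 4
Reactants: 5 benzyl 5-hydroxy-2,2,7-trimethyl-4H-1,3-benzodioxine-6-carboxylate
Product: 6 benzyl 2,2,7-trimethyl-5-[(trifluoromethylsulfonyl)oxy]-4H-1,3-benzodioxine-6-carboxylate
Conditions: Tf2O, pyridine, CH2Cl2, 0 °C
Reagents that add atoms: trifluoromethanesulfonic anhydride, O=S(=O)(OS(=O)(=O)C(F)(F)F)C(F)(F)F
Why: O-sulfonylation of the only free phenol turns ring A carbon 5 into the electrophilic partner for the diaryl ether coupling.

Step 5
Reactants: 7 2,5-dibromohydroquinone (2,5-dibromobenzene-1,4-diol)
Product: 8 1,4-bis(benzyloxy)-2,5-dibromobenzene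
Conditions: BnBr, K2CO3, DMF, 60 °C
Reagents that add atoms: benzyl bromide, BrCc1ccccc1
Why: Williamson ether synthesis protects both hydroquinone oxygens (the future oxygens on ring B carbons 3 and 6) with groups that survive organolithium reagents and leave under neutral hydrogenolysis.

Step 6
Reactants: 8 1,4-bis(benzyloxy)-2,5-dibromobenzene
Product: 10 [2,5-bis(benzyloxy)-4-bromophenyl]methanol, via aldehyde 9 (not isolated)
Conditions: n-BuLi (1.0 equiv), THF, −78 °C; DMF; then MeOH, NaBH4, 0 °C
Reagents that add atoms: N,N-dimethylformamide, CN(C)C=O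
Why: Bromine–lithium exchange on the symmetrical dibromide stops after one exchange at −78 °C, and formylation with in-flask borohydride reduction gives the benzylic alcohol that becomes the hydroxymethyl on ring B carbon 2.

Step 7
Reactants: 10 [2,5-bis(benzyloxy)-4-bromophenyl]methanol
Product: 11 {[2,5-bis(benzyloxy)-4-bromophenyl]methoxy}tri(propan-2-yl)silane
Conditions: i-Pr3SiCl, imidazole, DMF, 25 °C
Reagents that add atoms: triisopropylsilyl chloride, CC(C)[Si](Cl)(C(C)C)C(C)C
Why: Silylation of the primary alcohol installs a group that tolerates organolithiums, base, hydrogenolysis and trivalent iodine and cannot act as a leaving group.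

Step 8
Reactants: 11 {[2,5-bis(benzyloxy)-4-bromophenyl]methoxy}tri(propan-2-yl)silane
Product: 12 3,6-bis(benzyloxy)-2-bromo-5-{[(triisopropylsilyl)oxy]methyl}benzoic acid
Conditions: LiN(i-Pr)2, THF, −78 °C; CO2; cold 1 M HCl work-up
Reagents that add atoms: carbon dioxide, O=C=O
Why: Directed ortho-lithiation removes the ring hydrogen flanked by bromine and benzyloxy, the most acidic site (the future ring B carbon 4), and carboxylation places the future lactone carbonyl there.

Step 9
Reactants: 12 3,6-bis(benzyloxy)-2-bromo-5-{[(triisopropylsilyl)oxy]methyl}benzoic acid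
Product: 14 4,7-bis(benzyloxy)-3-methoxy-6-{[(triisopropylsilyl)oxy]methyl}-2-benzofuran-1(3H)-one (racemic), via hydroxyphthalide 13 (not isolated)
Conditions: n-BuLi (2.2 equiv), THF, −78 °C; DMF; cold 1 M HCl work-up; then MeOH, PPTS, 40 °C
Reagents that add atoms: N,N-dimethylformamide, CN(C)C=O; methanol, CO
Why: Bromine–lithium exchange on the lithium carboxylate and formylation give the ortho-formyl acid, which closes to the 3-hydroxyphthalide and is converted by acid-catalysed pseudo-ester formation into the base-stable racemic methyl acetal.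

Step 10
Reactants: 14 4,7-bis(benzyloxy)-3-methoxy-6-{[(triisopropylsilyl)oxy]methyl}-2-benzofuran-1(3H)-one
Product: 15 4,7-dihydroxy-3-methoxy-6-{[(triisopropylsilyl)oxy]methyl}-2-benzofuran-1(3H)-one (racemic)
Conditions: hydrogen (1 atm), Pd/C, EtOAc, 25 °C; handled under argon afterwards
Reagents that add atoms: none
Why: Hydrogenolysis cleaves both aryl benzyl ethers under neutral conditions that leave the silyl ether and the methyl acetal intact.

Step 11
Reactants: 6 benzyl 2,2,7-trimethyl-5-[(trifluoromethylsulfonyl)oxy]-4H-1,3-benzodioxine-6-carboxylate; 15 4,7-dihydroxy-3-methoxy-6-{[(triisopropylsilyl)oxy]methyl}-2-benzofuran-1(3H)-one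
Product: 16 benzyl 5-[(7-hydroxy-3-methoxy-1-oxo-6-{[(triisopropylsilyl)oxy]methyl}-1,3-dihydro-2-benzofuran-4-yl)oxy]-2,2,7-trimethyl-4H-1,3-benzodioxine-6-carboxylate (racemic)
Conditions: Pd(OAc)2, t-BuXPhos, K3PO4, toluene, 90 °C, argon
Reagents that add atoms: none
Why: Palladium-catalysed C–O cross-coupling (Buchwald–Hartwig-type diaryl ether synthesis) should join the electron-poor triflate on ring A carbon 5 to the hydroxyl on ring B carbon 6, because the hydroxyl on ring B carbon 3 is flanked by two substituents and hydrogen-bonded to the lactone carbonyl.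

Step 12
Reactants: 16 diaryl ether benzyl ester
Product: 17 5-[(7-hydroxy-3-methoxy-1-oxo-6-{[(triisopropylsilyl)oxy]methyl}-1,3-dihydro-2-benzofuran-4-yl)oxy]-2,2,7-trimethyl-4H-1,3-benzodioxine-6-carboxylic acid (racemic)
Conditions: hydrogen (1 atm), Pd/C, EtOAc, 25 °C
Reagents that add atoms: none
Why: Hydrogenolysis of the benzyl ester frees the hindered carboxylic acid on ring A carbon 6 without any hydrolytic step, so the phthalide, acetonide and silyl ether are not exposed to base or acid.

Step 13
Reactants: 17 diaryl ether acid (free ring A carboxyl and free ring B phenol)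
Product: 20 protected depsidone (ring A acetonide; CH2OSi(i-Pr)3 on ring B; free ring B phenol; racemic methyl acetal), via quinone monoketal 18 (not isolated), via oxa-Michael adduct 19 (not isolated)
Conditions: PhI(OAc)2 (1.05 equiv), MeOH, −10 to 0 °C; solvent exchange to toluene; camphorsulfonic acid (0.2 equiv), 4 Å molecular sieves, 0 to 40 °C
Reagents that add atoms: none
Why: Proposed new method: trivalent iodine oxidises the only free phenol (on ring B carbon 3) to an aryloxy-stabilised cation that methanol captures at ring B carbon 6 to give the mixed methyl aryl ketal dienone 18; under anhydrous acid the ring A carboxylic acid adds to ring B carbon 1, the hydrogen-bearing β-carbon of the enone, to give 19, and ionisation of the ketal with loss of methanol and of the proton on carbon 1 restores the arene as 20. The closest known reactions are the oxidation of para-alkoxyphenols to quinone monoketals with PhI(OAc)2 in methanol and the acid-promoted addition–elimination of nucleophiles at the carbon next to the ketal carbon, but a tethered carboxylic acid has not been used as the nucleophile on this substrate class. The seven-membered lactone closes in a 7-exo-trig oxa-Michael mode. No stereocentre is created, because the sp3 centres of 19 at ring B carbons 1 and 6 are erased on aromatisation and the racemic acetal carbon is not touched. The step needs attack at ring B carbon 1 rather than at carbon 5, which is the more electrophilic β-carbon and would also close a seven-membered ring, and this is secured because carbon 5 bears no hydrogen, so its adduct cannot aromatise and reverts, as would an acyloxy ketal formed by capture at carbon 6. The silyl ether offers no leaving group α to the dienone, the sieves prevent hydrolysis of the ketal to the quinone, and removing methanol before the acid stage prevents exchange of the ring A aryloxy group.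

Step 14
Reactants: 20 protected depsidone
Product: 21 racemic lactol (all hydroxyls free, lactol carbon unassigned)
Conditions: 1 M aqueous H2SO4–THF (1:2), 45 °C, dilute
Reagents that add atoms: water, O
Why: Acid-catalysed hydrolysis should cleave the acetonide, the silyl ether and the methyl acetal in one operation, the non-nucleophilic counter-ion avoids benzylic substitution, and the aryl ester of the depsidone, which is labile only to base, stays closed.

Step 15
Reactants: 21 racemic lactol
Product: 22 (S)-pentaacetate (acetates on both phenol oxygens, both CH2O groups and the lactol O)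
Conditions: Ac2O (8 equiv), i-Pr2NEt, (2S,3R)-HyperBTM (10 mol%), CH2Cl2–THF, 0 °C
Reagents that add atoms: acetic anhydride, CC(=O)OC(C)=O
Why: Acylative dynamic kinetic resolution, in which the phenols and primary alcohols are acetylated without stereochemical consequence, the lactol enantiomers interconvert through the ring-opened formyl carboxylate under the amine base, and the chiral isothiourea acyl-transfer catalyst acetylates one of them faster to set the (S) acylal, the mirror-image catalyst being used if the sense of induction on this substrate is the opposite.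

Step 16
Reactants: 22 (S)-pentaacetate
Product: 23 target depsidone with (S)-configured lactol carbon
Conditions: immobilised Candida antarctica lipase B, n-BuOH, 2-methyltetrahydrofuran, 20 °C
Reagents that add atoms: none
Why: Lipase-catalysed transesterification cleaves each acetate at the acyl carbon under neutral, non-aqueous conditions, so the C–O bonds at the acetal carbon are not broken and the (S) configuration set in step 15 should be retained.

Compound list

1 | orsellinic acid (2,4-dihydroxy-6-methylbenzoic acid) | Cc1cc(O)cc(O)c1C(=O)O | starting material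
2 | benzyl 2,4-dihydroxy-6-methylbenzoate | Cc1cc(O)cc(O)c1C(=O)OCc1ccccc1 | intermediate
3 | benzyl 3-formyl-2,4-dihydroxy-6-methylbenzoate | Cc1cc(O)c(C=O)c(O)c1C(=O)OCc1ccccc1 | intermediate
4 | benzyl 2,4-dihydroxy-3-(hydroxymethyl)-6-methylbenzoate | Cc1cc(O)c(CO)c(O)c1C(=O)OCc1ccccc1 | intermediate (not isolated)
5 | benzyl 5-hydroxy-2,2,7-trimethyl-4H-1,3-benzodioxine-6-carboxylate | Cc1cc2OC(C)(C)OCc2c(O)c1C(=O)OCc1ccccc1 | intermediate
6 | benzyl 2,2,7-trimethyl-5-[(trifluoromethylsulfonyl)oxy]-4H-1,3-benzodioxine-6-carboxylate | Cc1cc2OC(C)(C)OCc2c(OS(=O)(=O)C(F)(F)F)c1C(=O)OCc1ccccc1 | intermediate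
7 | 2,5-dibromohydroquinone | Oc1cc(Br)c(O)cc1Br | starting material
8 | 1,4-bis(benzyloxy)-2,5-dibromobenzene | Brc1cc(OCc2ccccc2)c(Br)cc1OCc1ccccc1 | intermediate
9 | 2,5-bis(benzyloxy)-4-bromobenzaldehyde | O=Cc1cc(OCc2ccccc2)c(Br)cc1OCc1ccccc1 | intermediate (not isolated)
10 | [2,5-bis(benzyloxy)-4-bromophenyl]methanol | OCc1cc(OCc2ccccc2)c(Br)cc1OCc1ccccc1 | intermediate
11 | {[2,5-bis(benzyloxy)-4-bromophenyl]methoxy}tri(propan-2-yl)silane | CC(C)[Si](OCc1cc(OCc2ccccc2)c(Br)cc1OCc1ccccc1)(C(C)C)C(C)C | intermediate
12 | 3,6-bis(benzyloxy)-2-bromo-5-{[(triisopropylsilyl)oxy]methyl}benzoic acid | CC(C)[Si](OCc1cc(OCc2ccccc2)c(Br)c(C(=O)O)c1OCc1ccccc1)(C(C)C)C(C)C | intermediate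
13 | 4,7-bis(benzyloxy)-3-hydroxy-6-{[(triisopropylsilyl)oxy]methyl}-2-benzofuran-1(3H)-one (racemic) | OC1OC(=O)c2c(OCc3ccccc3)c(CO[Si](C(C)C)(C(C)C)C(C)C)cc(OCc3ccccc3)c12 | intermediate (not isolated)
14 | 4,7-bis(benzyloxy)-3-methoxy-6-{[(triisopropylsilyl)oxy]methyl}-2-benzofuran-1(3H)-one (racemic) | COC1OC(=O)c2c(OCc3ccccc3)c(CO[Si](C(C)C)(C(C)C)C(C)C)cc(OCc3ccccc3)c12 | intermediate
15 | 4,7-dihydroxy-3-methoxy-6-{[(triisopropylsilyl)oxy]methyl}-2-benzofuran-1(3H)-one (racemic) | COC1OC(=O)c2c(O)c(CO[Si](C(C)C)(C(C)C)C(C)C)cc(O)c12 | intermediate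
16 | benzyl 5-[(7-hydroxy-3-methoxy-1-oxo-6-{[(triisopropylsilyl)oxy]methyl}-1,3-dihydro-2-benzofuran-4-yl)oxy]-2,2,7-trimethyl-4H-1,3-benzodioxine-6-carboxylate (racemic) | Cc1cc2OC(C)(C)OCc2c(c1C(=O)OCc1ccccc1)Oc1cc(CO[Si](C(C)C)(C(C)C)C(C)C)c(O)c2C(=O)OC(OC)c12 | intermediate
17 | diaryl ether acid, precursor of the key step (free carboxyl on ring A, hydrogen on ring B carbon 1, free hydroxyl on ring B carbon 3, racemic acetal carbon) | Cc1cc2OC(C)(C)OCc2c(c1C(=O)O)Oc1cc(CO[Si](C(C)C)(C(C)C)C(C)C)c(O)c2C(=O)OC(OC)c12 | intermediate
18 | ring B quinone monoketal (ketone at carbon 3, methyl aryl ketal at carbon 6; diastereomer mixture) | Cc1cc2OC(C)(C)OCc2c(c1C(=O)O)OC1(OC)C=C(CO[Si](C(C)C)(C(C)C)C(C)C)C(=O)C2=C1C(OC)OC2=O | intermediate (not isolated)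
19 | oxa-Michael adduct (ester C–O bond to ring B carbon 1 formed, ketal at carbon 6 intact, enol form; diastereomer mixture) | Cc1cc2OC(C)(C)OCc2c2c1C(=O)OC1C(CO[Si](C(C)C)(C(C)C)C(C)C)=C(O)C3=C(C(OC)OC3=O)C1(OC)O2 | intermediate (not isolated)
20 | protected depsidone, product of the key step (acetonide on ring A, CH2OSi(i-Pr)3 on ring B carbon 2, free hydroxyl on ring B carbon 3, racemic methyl acetal) | Cc1cc2OC(C)(C)OCc2c2c1C(=O)Oc1c(CO[Si](C(C)C)(C(C)C)C(C)C)c(O)c3C(=O)OC(OC)c3c1O2 | intermediate
21 | racemic lactol (the target constitution, lactol carbon unassigned) | Cc1cc(O)c(CO)c2c1C(=O)Oc1c(CO)c(O)c3c(c1O2)C(O)OC3=O | intermediate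
22 | (S)-pentaacetate of 21 | Cc1cc(OC(C)=O)c(COC(C)=O)c2c1C(=O)Oc1c(COC(C)=O)c(OC(C)=O)c3c(c1O2)[C@@H](OC(C)=O)OC3=O | intermediate
23 | target depsidone, (S) at the lactol carbon (ring A: CH3, OH, CH2OH; ring B: CH2OH, OH, hydroxy-lactone) | Cc1cc(O)c(CO)c2c1C(=O)Oc1c(CO)c(O)c3c(c1O2)[C@@H](O)OC3=O | target

Total steps: 16. Longest linear sequence: 12 steps (steps 5 to 16); the ring A branch (steps 1 to 4) joins at step 11.

Steps most likely to fail

Step 13. The mixed ketal may ionise and shed the ring A aryloxy group (to the quinone or a dimethyl ketal) faster than the carboxyl adds at ring B carbon 1, or the carboxyl may be held in an unproductive adduct at carbon 6 or carbon 5. The fallback uses known reactions only and reverses the order of bond formation (ester first, ether last); it sets out from 14 and 6 and returns to the route at 20. Electrophilic bromination of 14 (NBS, MeCN, 25 to 50 °C) should enter the only free position of ring B (carbon 1), giving the bromide F1. Miyaura borylation (bis(pinacolato)diboron, PdCl2(dppf), KOAc, dioxane, 90 °C) gives the pinacol boronate F2, and oxidation (aqueous H2O2, pH 7 phosphate buffer, THF, 0 °C) gives the phenol F3. In parallel, hydrogenolysis of 6 (hydrogen, Pd/C, EtOAc) frees the acid triflate F4. This is converted under neutral conditions (1-chloro-N,N,2-trimethylprop-1-en-1-amine, CH2Cl2) into the acid chloride F5, which is esterified with F3 (Et3N, DMAP) to the aryl ester F6. Hydrogenolysis of both benzyl ethers gives the bis-phenol F7. Intramolecular palladium-catalysed C–O coupling of the hydroxyl on ring B carbon 6 with the ring A triflate (Pd(OAc)2, t-BuXPhos, K3PO4, toluene, 80 °C) then closes the seven-membered ring to 20. The hindered 2,6-disubstituted aroyl group should resist migration to the neighbouring oxygen during that step.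

Step 11. Reductive elimination at the di-ortho-substituted ring A carbon may be slow, so that triflate cleavage or binding of the chelating phenoxide on ring B carbon 3 to palladium takes over. The fallback replaces catalysis by addition–elimination; it sets out from 5 and returns at 16. Phenol 5 is converted into the aryl fluorosulfate F8 (SO2F2, Et3N, CH2Cl2) and, by nucleophilic deoxyfluorination (NMe4F, DMF, 60 to 80 °C), into the aryl fluoride F9. SNAr of the less hindered phenoxide of 15 (on ring B carbon 6) on F9, activated by the ortho ester (Cs2CO3, DMSO, 100 °C), should then give 16.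

Step 16. Enzymatic cleavage of the hindered aryl acetates may stall, and a slow reaction gives the freed lactol time to lose configuration. The fallback avoids aryl acetates altogether; it sets out from 21 and returns at 23. Lipase-catalysed acetylation of 21 with vinyl acetate in 2-methyltetrahydrofuran under dynamic kinetic resolution (lipase chosen by screening for the (S) acylal) should acetylate only the two primary alcohols and the lactol, giving the triacetate F10 with both phenols free. Alcoholysis with the same lipase and n-BuOH then releases 23; an enzyme that accepts the lactol for acylation also accepts its acetate for cleavage.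

Further compounds

F1 | step 13 | 4,7-bis(benzyloxy)-5-bromo-3-methoxy-6-{[(triisopropylsilyl)oxy]methyl}-2-benzofuran-1(3H)-one | COC1OC(=O)c2c(OCc3ccccc3)c(CO[Si](C(C)C)(C(C)C)C(C)C)c(Br)c(OCc3ccccc3)c12
F2 | step 13 | 4,7-bis(benzyloxy)-3-methoxy-5-(4,4,5,5-tetramethyl-1,3,2-dioxaborolan-2-yl)-6-{[(triisopropylsilyl)oxy]methyl}-2-benzofuran-1(3H)-one | COC1OC(=O)c2c(OCc3ccccc3)c(CO[Si](C(C)C)(C(C)C)C(C)C)c(B4OC(C)(C)C(C)(C)O4)c(OCc3ccccc3)c12
F3 | step 13 | 4,7-bis(benzyloxy)-5-hydroxy-3-methoxy-6-{[(triisopropylsilyl)oxy]methyl}-2-benzofuran-1(3H)-one | COC1OC(=O)c2c(OCc3ccccc3)c(CO[Si](C(C)C)(C(C)C)C(C)C)c(O)c(OCc3ccccc3)c12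
F4 | step 13 | 2,2,7-trimethyl-5-[(trifluoromethylsulfonyl)oxy]-4H-1,3-benzodioxine-6-carboxylic acid | Cc1cc2OC(C)(C)OCc2c(OS(=O)(=O)C(F)(F)F)c1C(=O)O
F5 | step 13 | 2,2,7-trimethyl-5-[(trifluoromethylsulfonyl)oxy]-4H-1,3-benzodioxine-6-carbonyl chloride | Cc1cc2OC(C)(C)OCc2c(OS(=O)(=O)C(F)(F)F)c1C(Cl)=O
F6 | step 13 | aryl ester of F4 with the new phenol oxygen of F3 | Cc1cc2OC(C)(C)OCc2c(OS(=O)(=O)C(F)(F)F)c1C(=O)Oc1c(CO[Si](C(C)C)(C(C)C)C(C)C)c(OCc2ccccc2)c2C(=O)OC(OC)c2c1OCc1ccccc1
F7 | step 13 | bis-phenol from F6 (both ring B hydroxyls free, ring A triflate intact) | Cc1cc2OC(C)(C)OCc2c(OS(=O)(=O)C(F)(F)F)c1C(=O)Oc1c(CO[Si](C(C)C)(C(C)C)C(C)C)c(O)c2C(=O)OC(OC)c2c1O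
F8 | step 11 | benzyl 5-[(fluorosulfonyl)oxy]-2,2,7-trimethyl-4H-1,3-benzodioxine-6-carboxylate | Cc1cc2OC(C)(C)OCc2c(OS(=O)(=O)F)c1C(=O)OCc1ccccc1
F9 | step 11 | benzyl 5-fluoro-2,2,7-trimethyl-4H-1,3-benzodioxine-6-carboxylate | Cc1cc2OC(C)(C)OCc2c(F)c1C(=O)OCc1ccccc1
F10 | step 16 | (S)-triacetate of 21 (acetates on both CH2O groups and the lactol O; phenols free) | Cc1cc(O)c(COC(C)=O)c2c1C(=O)Oc1c(COC(C)=O)c(O)c3c(c1O2)[C@@H](OC(C)=O)OC3=O
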